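Blue has 6.6 % of its electrophile left at 4.00 d, less than the 35.8 % in teal at the same time, although teal also carries more nucleophile than electrophile.

in all of them: electrophile 0.40 M

| run | nucleophile | solid base | protic impurity | remark | time |
|---|---|---|---|---|---|
| teal | 0.68 M | 0.40 M | 0.020 M | run made earlier |  |
| blue | 1.4 M | 0.40 M | 0.020 M | run made earlier |  |
| west | 0.600 M | 0.400 M | 0.0200 M |  | 6.0 d |
| north | 1.20 M | 0.400 M | 0.0200 M |  | 6.0 d |

| run | time / d | electrophile / % | target / % |
|---|---|---|---|
| teal | 1.04 | 66.1 | 27.6 |
| teal | 2.00 | 49.2 | 32.9 |
| teal | 3.00 | 41.8 | 38.6 |
| teal | 4.00 | 35.8 | 41.3 |
| blue | 0.500 | 61.2 | 31.1 |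
| blue | 1.67 | 26.7 | 51.6 |
| blue | 2.50 | 16.5 | 55.3 |
| blue | 4.00 | 6.6 | 60.5 |

(each reading ± 1 percentage point)

- solid base is a solid; its amount is given per volume of the solution
- at the start none of the solid base is in solution

* part of the electrophile that has reacted at the end, west
* part of the electrophile that has reacted at the end, north
* what raising the concentration of nucleophile from its lowest to its highest value here does to the part of the electrophile that has reacted (changes below 5 percentage points count as none) (no change / it falls / it rises)

The bench rule takes one nucleophile per electrophile as the even case, the zero of the scale, and counts any excess as safe: teal has 1.70 equivalents and west 1.50. Teal shows where this rule stops. Its first-order rate of electrophile loss is 0.398 /d over the first interval and 0.155 /d between its last two readings, a fall by a factor of 2.57. From [nucleophile] at those two stages I reckon a fall of 1.41 if one nucleophile is spent per electrophile and 2.86 if two are, so I read two from these readings.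

Over the span of teal's readings the even case therefore moves to two equivalents. I carry the cover, which is 75.0 % for west: the charged [nucleophile] over two times the charged [electrophile], the part of the electrophile that the charged nucleophile serves at two per electrophile. On this count nucleophile is the limiting reagent in west, while north has a cover of 150 %. Teal's early rate gives a second-order constant of 0.731 /M/d. Integrating with two nucleophile spent per electrophile, I get 63.7 % reacted in west and 93.5 % in north.

The forecast, holding that “nucleophile is probably being lost faster than electrophile”, gives 66 % for west and 95 % for north, and for the trend, it rises. I stand slightly lower on both flasks.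

The flask gives 65.5 % for west and 94.6 % for north, and from the lowest to the highest nucleophile it rises, by 29 percentage points.

    electrophile + nucleophile → acid set free + target (k = 9.23 × 10⁻⁶ /M/s)
    nucleophile + acid set free ⇌ protonated nucleophile, settled at all times (K = 7000 /M)
    acid set free + free base ⇌ salt of the base (K = 510 /M, k = 0.00157 /M/s)
    solid base ⇌ free base, rate k4*(cs4 - [free base]) while solid is left; crystals form when [free base] > cs4 (solubility = 0.270 M, k = 3.34 × 10⁻⁶ /s)
    protic impurity + free base → quenched reagent (k = 0.00106 /M/s)
    target ⇌ isomer of the product (K = 0.587, k = 1.04 × 10⁻⁵ /s)

In west the coupling of electrophile and nucleophile has 81 % of its turnover up to 6.0 d behind it at 3.00 d, while free nucleophile drops to 29.3 % of its charge and protonated nucleophile climbs to 0.210 M. By 6.00 d free nucleophile in west stands at 15.5 %, the part reacted is still under the cover of 75.0 %, 1.94 nucleophile have left the free form per electrophile reacted, and solid base is down to 39.0 % of its charge. West passes its cover later, with 92.5 % reacted at 60.0 d. The neighbour of west charged with 0.15 M of nucleophile has a cover of 18.7 % and reaches 19.7 %.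

All runs come from a simulation with made-up constants; noise was put on by code.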